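A one-step world, substrate with reagent to target, reads a flat line as the end of a flask, so we begin by asking how fast the teal flask goes flat.

| flask | substrate | reagent in the second phase | temperature | remark | time | volume of the second phase over the first |
|---|---|---|---|---|---|---|
| teal | 20 mM | 0.90 equiv | 25 °C | the very flask that is asked about, followed so far |  |  |
| violet | 13 mM | 0.90 equiv | 10 °C | run made earlier |  |  |
| flask | 20 mM | 0.900 equiv | 25 °C |  | 20 min | 0.50 |

| run | time / min | target / % |
|---|---|---|
| teal | 1.50 | 12.7 |
| teal | 3.00 | 25.9 |
| teal | 6.00 | 37.7 |
| teal | 10.0 | 43.4 |
| teal | 20.0 | 42.7 |
| violet | 2.00 | 5.3 |
| violet | 3.00 | 8.7 |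
| violet | 6.00 | 18.0 |
| violet | 10.0 | 25.9 |
| violet | 20.0 | 37.7 |

(standard deviation of a reading: 0.5 percentage points)

- in the second phase: reagent in the second phase; everything else is in the first
- charges count per volume of the first phase; a concentration in a rate is the amount of a species over the volume of its own phase; every rate counts per litre of the first phase
- additions bring no volume worth counting
- the earlier runs hold the two phases in the same ratio of volumes as the flask asked about
- a reading or a percentage of target counts all its forms, free or not

- summer: at 20 min add substrate, 50.0 % of the amount charged, then wait 10 min
- winter: at 20 min raise the temperature by 25 K, then wait 10 min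
- noon: change nothing and wait 10 min more

* target, in percent of the substrate first charged, at 20 min
* what to do for the largest gain in target; "none" if nothing gains more than 2 percentage points (summer / winter / noon / none)
* target present, in percent of the substrate first charged, after winter
* target present, in percent of the substrate first charged, after noon

We define the shortfall half-time as the time in which the distance of target from its plateau halves. Taking the last teal reading, 42.7 %, as the plateau, the distance goes from 17 percentage points at 3.00 min to 5 points at 6.00 min, a half-time of 1.72 min. That leaves 0.99 points at 10.0 min, so we count that reading into the plateau too. Going round again with the plateau at 43.0 % gives a shortfall half-time of 1.79 min. By 20 min our reckoning leaves the teal flask 0.023 points of shortfall, so we commit to 43.0 % now and to no gain from noon; the half-time speaks to waiting, not to additions or heat.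

The forecast gives 43 % now, 43 % after noon, 42 % after winter, and chooses summer; of heating it says: “Heating only re-equilibrates quickly, with perhaps a slight loss.”

The teal flask gives 43.3 % now, 42.2 % after noon and 80.6 % after winter, so the best choice is winter, with a gain of 37 points against 3.1 points for summer.

    substrate + reagent in the reaction phase → target (k = 0.261 M⁻¹ s⁻¹, Ea = 51.0 kJ mol⁻¹)
    target ⇌ isomer of the product (K = 1.06, k = 0.00115 s⁻¹, Ea = 91.0 kJ mol⁻¹, ΔH = −84.0 kJ mol⁻¹)
    crystals ⇌ target, rate k3*(cs3 - [target]) while solid is left; crystals form when [target] > cs3 (solubility = 17.0 mM, k = 0.241 s⁻¹)
    reagent in the reaction phase ⇌ reagent in the second phase, rate k4*([reagent in the reaction phase] - [reagent in the second phase]/K4) per volume of the first phase (partition coefficient = 1.06, kL = 0.00859 s⁻¹)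
    (constants at 25 °C)

The flat line in the teal flask was a balance and not an end: from 10.0 min to 20.0 min target stood at 43.4 % and then 43.3 %, while substrate fell from 40.1 % to 25.9 % and isomer of the product rose from 16.5 % to 30.8 %. The main reason why target stands there is its turning into isomer of the product, both ways: the same run without that turning gives 74.1 % at 20 min instead of 43.3 %. Winter's gain rests in part on the falling back of isomer of the product to target: without that step the gain of 37 points becomes −29 points.

For the same recipe read at 5.0 min, the shortfall half-time gives 35.2 %, and the simulation gives 35.7 %.

(The numbers in the tables were computed with constants of no real substance; the scatter is artificial.)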